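**Assumption:** the target has no stereocentres and no configurationally stable axis, so it is achiral and the "single enantiomer" requirement is met without any stereocontrol; the only stereochemistry in the route is alkene geometry in intermediates 7 and 8.

## Retrosynthetic overview
1. The usual disconnection (Friedel–Crafts or aryl-metal formation of the tetra-ortho-substituted diaryl ketone bond) is avoided; ring B is instead built de novo onto the ketone in the last step.
2. Target 9 ⇒ Diels–Alder/aromatisation of ynone 3 (ring A, C=O, ring-B C1/C6, CH2OAc) with trioxygenated vinylketene acetal 8 (ring-B C2–C5 carrying OH, H, Me, OMe).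
3. Ynone 3 ⇒ acyl Sonogashira coupling of 2,6-dimethoxybenzoyl chloride 1 with propargyl acetate 2.
4. Diene 8 ⇒ syn-γ-enolisation/silylation of (Z)-enoate 7 ⇒ syn-carbocupration of ynoate 6 ⇒ methyl propargyl ether 4 + methyl chloroformate 5.
5. Ring order: ring A is purchased; ring B is formed last, in Step 5.

## Route

**Step 1**
Reactants: 1, 2,6-dimethoxybenzoyl chloride; 2, prop-2-yn-1-yl acetate (propargyl acetate)
Product: 3, 4-(2,6-dimethoxyphenyl)-4-oxobut-2-yn-1-yl acetate
Conditions: PdCl2(PPh3)2 (2 mol %), CuI (4 mol %), Et3N (1.2 equiv), THF, rt
Reagents that add atoms: none (both partners are numbered reactants)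
Why: Acyl Sonogashira coupling — Pd(0) inserts into the aroyl C–Cl bond and the copper acetylide of 2 transmetalates, giving the ynone at room temperature, where decarbonylation and ionisation of the propargylic acetate are slow and 1 has no α-hydrogen for ketene formation.

**Step 2**
Reactants: 4, 3-methoxyprop-1-yne (methyl propargyl ether); 5, methyl chloroformate
Product: 6, methyl 4-methoxybut-2-ynoate
Conditions: n-BuLi, THF, −78 °C; then ClCO2Me, −78 → 0 °C
Reagents that add atoms: none (methyl chloroformate is numbered reactant 5)
Why: Deprotonation of the terminal alkyne and C-acylation of the lithium acetylide with a chloroformate is the standard preparation of 2-ynoates.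

**Step 3**
Reactants: 6, methyl 4-methoxybut-2-ynoate
Product: 7, methyl (Z)-4-methoxy-3-methylbut-2-enoate (CH2OMe cis to CO2Me)
Conditions: Me2CuLi (1.2 equiv, from MeLi/CuI), THF, −78 °C; MeOH quench at −78 °C, then aq NH4Cl
Reagents that add atoms: lithium dimethylcuprate, [Li+].C[Cu-]C
Why: Stereospecific syn-carbocupration (cuprate conjugate addition to an ynoate), quenched cold before the vinylcopper/allenolate equilibrates, puts the new methyl cis to the α-H and therefore CH2OMe cis to the ester (Z), the geometry Step 4 needs.

**Step 4**
Reactants: 7, methyl (Z)-4-methoxy-3-methylbut-2-enoate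
Product: 8, (3E)-1,4-dimethoxy-3-methyl-1-(trimethylsilyloxy)buta-1,3-diene (4-OMe trans to C2; C1=C2 geometry inconsequential, as C1 becomes an aromatic carbon)
Conditions: LDA (1.1 equiv), THF, −78 °C; TMSCl, −78 °C → rt; pentane, filter, concentrate, use directly
Reagents that add atoms: chlorotrimethylsilane, C[Si](C)(C)Cl
Why: Kinetic γ-deprotonation of an enoate by LDA removes the proton from the γ-carbon cis to the ester (lithium–carbonyl-directed syn-γ rule, reinforced by the acidifying OMe), so only CH2OMe is enolised; A(1,3) strain with the ester turns the OMe outward to give the 3E dienolate, which TMSCl traps on oxygen as the silyl ketene acetal.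

**Step 5**
Reactants: 3, 4-(2,6-dimethoxyphenyl)-4-oxobut-2-yn-1-yl acetate; 8, (3E)-1,4-dimethoxy-3-methyl-1-(trimethylsilyloxy)buta-1,3-diene (1.5–2 equiv)
Product: 9, Preacredinone A, [2-(2,6-dimethoxybenzoyl)-3-hydroxy-6-methoxy-5-methylphenyl]methyl acetate
Conditions: PhMe, 0 → 60 °C; then 1 M HCl, THF, 0 °C
Reagents that add atoms: none (aqueous acid supplies only H)
Why: Brassard-type Diels–Alder benzannulation — the diene is polarised by its two-oxygen terminus, so C4 (CH–OMe) bonds to the ynone β-carbon (bearing CH2OAc) and the acetal carbon to the α-carbon (bearing the aroyl); the 1,4-cyclohexadiene adduct then aromatises by loss of MeOH from the mixed acetal, and acid cleaves the aryl O–TMS, giving OH ortho to the ketone and OMe para to it with no stereocentre to set.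

## Compound list
1 | 2,6-dimethoxybenzoyl chloride | COc1cccc(OC)c1C(=O)Cl | starting material
2 | prop-2-yn-1-yl acetate | CC(=O)OCC#C | starting material
3 | 4-(2,6-dimethoxyphenyl)-4-oxobut-2-yn-1-yl acetate | COc1cccc(OC)c1C(=O)C#CCOC(C)=O | intermediate
4 | 3-methoxyprop-1-yne | COCC#C | starting material
5 | methyl chloroformate | COC(=O)Cl | starting material
6 | methyl 4-methoxybut-2-ynoate | COCC#CC(=O)OC | intermediate
7 | methyl (Z)-4-methoxy-3-methylbut-2-enoate | COC/C(C)=C\C(=O)OC | intermediate
8 | (3E)-1,4-dimethoxy-3-methyl-1-(trimethylsilyloxy)buta-1,3-diene | CO/C=C(C)/C=C(OC)O[Si](C)(C)C | intermediate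
9 | Preacredinone A | COc1cccc(OC)c1C(=O)c1c(O)cc(C)c(OC)c1COC(C)=O | target

## Summary
Total steps: 5. Longest linear sequence: 4 (4 → 6 → 7 → 8 → 9); the ynone arm is 1 step.

Three steps most likely to fail, each with a fallback that changes the approach:

1. **Step 5 (Diels–Alder/aromatisation).** This acyclic 1,1,4-trioxygenated diene is untested in this reaction type. Possible failures are a sluggish cycloaddition, [2+2] or open-chain Michael products, or loss of silanol instead of MeOH, which would give the O-methyl ether of the target.
 Fallback: replace 8 with the geometry-locked cyclic diene 4-methyl-2-(tert-butyldimethylsilyloxy)furan (from 4-methyl-2(5H)-furanone, TBSOTf/Et3N). Furan Diels–Alder and oxa-bridge opening with an ynone carrying CH2OTBS gives the hydroquinone with the same regiochemistry. Then methylate the non-chelated 5-OH (MeI/K2CO3) and exchange TBS for acetate.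

2. **Step 4 (regio- and stereoselective dienolate formation).** Deprotonation at the C3-methyl, or formation of the 3Z (OMe-inside) isomer, would give a useless or unreactive diene.
 Fallback: use a precursor with only one enolisable site. Make methyl 4,4-dimethoxy-3-methylbutanoate (HWE of methylglyoxal dimethyl acetal with trimethyl phosphonoacetate, then H2, Pd/C), eliminate MeOH from the acetal to the enol ether (TMSOTf, i-Pr2NEt), and form the ketene acetal by simple α-deprotonation (LDA, TMSCl).

3. **Step 1 (acyl Sonogashira with a di-ortho-substituted aroyl chloride and a propargylic acetate).** The coupling may be slow, or Pd may ionise the acetate.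
 Fallback: add lithiated tert-butyldimethylsilyl propargyl ether to 2,6-dimethoxybenzaldehyde, oxidise the propargylic alcohol (MnO2 or Dess–Martin), then exchange TBS for acetate (HF·pyridine; Ac2O, pyridine).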